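## The problem

The target 24 is a 5,7,2'-trihydroxyisoflavone (chromone rings A and C, aryl ring B on C3). Ring B carries a 2,2-dimethylpyran (ring D) fused linearly through O–C4' and C4(D)–C5', and ring A carries a (2S)-2-hydroxy-3-methylbut-3-enyl chain (C1''–C4'', methyl on C3'') at C6, between O5 and O7. Three regiochemical decisions must be made without ambiguity: C6 and not C8 on ring A, C5' and not C3' for the pyran on ring B, and the union of the two aryl halves at C3. There is one stereocentre, C2''. No neighbouring stereocentre or ring can direct its formation, so a reagent or catalyst must set it, and because it is allylic it must afterwards be kept away from ionising conditions. The fragile parts are: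

- the electron-rich chromene alkene of ring D, which peracids, dioxiranes, OsO4 and halonium sources attack;
- the allylic alcohol with its 1,1-disubstituted alkene next to O5 and O7, on which acid would close a furan or pyran ring;
- the chromone, which hard nucleophiles open and hydrides reduce;
- four phenols, of which the 5-OH is chelated to the C4 carbonyl and binds Lewis-acidic metals.

The last deprotection therefore has to be neutral or buffered, which points to silyl ethers and fluoride. The enabling feature is that C2''(OH)–C3''(=C4''H2)–CH3 is the 1,3-transposed form of an (E)-allylic alcohol C2''=C3''(CH3)–C4''H2OH. A hydroxyl-directed, catalyst-controlled epoxidation of that alcohol forms the C2''–O bond with defined configuration and ignores the ring D alkene, and reductive opening at C3'' then moves the double bond to C3''=C4''.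

## Retrosynthesis

**24 back to 21.** Target 24 differs from 23 only by three O–Si bonds. In 23 the C3''=C4'' alkene and the C2'' hydroxyl are traced back to the epoxy iodide 22 (the C3''–O bond restored, iodine on C4''), and 22 to the epoxy alcohol 21. The alternatives would be reduction of a C2'' ketone or addition of an isopropenyl metal to an arylacetaldehyde. The transposition is preferred because the C2''–O bond is made once and never broken, and the terminal alkene appears only two steps from the end. The forward steps must leave the oxirane intact until Zn triggers the elimination.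

**21 back to 20 (key disconnection).** Both C–O bonds of the oxirane are cut, which leads to the achiral (E)-allylic alcohol 20. Epoxidising a 6-prenyl group and isomerising with base, or dihydroxylating it and dehydrating, would need an oxidant without a directing handle, and such oxidants attack the ring D alkene. Here the primary hydroxyl ties the reacting alkene to the catalyst. The precursor has no stereocentre. The forward reaction must supply enantiofacial control from a tartrate ligand, needs a single alkene geometry, and needs every phenol masked.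

**20 back to 17 and 18.** The hydroxyl of 20 comes from the enal 19 by 1,2-reduction. The C2''=C3'' double bond of 19 is cut by cross-metathesis logic into the 6-allyl compound 17 and methacrolein 18. Allylic oxidation of a prenyl group with SeO2 would reach 20 from the other side, but it gives alcohol and aldehyde together and needs the prenyl group first. Metathesis with an α-substituted enal delivers the (E)-isomer under thermodynamic control. The forward reaction must leave the chromene alkene alone.

**17 back to 15.** The three silyl ethers of 17 are taken back to the triphenol 16, and this to the bis-MOM ether 15. The MOM acetals survive base, Pd and heat during the assembly but cannot be removed at the end, because acid would destroy the side chain. The exchange is therefore placed at the allyl stage, where the chromene is the only acid-sensitive unit.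

**15 back to 14 and 7.** The C3–C1' bond is cut into the 3-iodochromone 14 and the aryl boronate 7 (Suzuki–Miyaura coupling). Acylating an unprotected ring A triphenol with a ring B acetic acid and inserting C2 would be shorter, but it would leave C6/C8, C5'/C3' and the differentiation of four phenols to be solved late. The chosen cut gives two fragments of similar size, each with its regiochemistry already fixed.

**14 back to 13.** The C6–C1'' bond is cut and the allyl group is reconnected through its other terminus to O5, giving the 5-allyl ether 13 (aromatic Claisen rearrangement). C6 is the only unsubstituted ortho position of O5, so the regiochemistry is structural. Halogenation or C-alkylation of ring A would give C6/C8 mixtures and, after the coupling, would hit ring B first.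

**13 back to 8 and 10.** O1–C2 and C3–I are cut, and C2 is removed as a one-carbon unit, through the enaminone 12 to the acetophenone 11. The allyl group of 11 comes from allyl bromide 10, and the MOM group leads back to 9 and to 2,4,6-trihydroxyacetophenone 8. Because 8 is symmetric, the two hydroxyls left after protection of the 4-OH are equivalent: one is allylated and the other closes the ring, so no regiochemical choice arises.

**7 back to 1 and 2.** The C–B bond of 7 leads through the aryllithium 6 to the bromochromene 5. Cutting O–C2(D) and C4(D)–C5' of ring D gives the aryl propargyl ether 4 (Claisen cascade), then the phenol 3, and finally 4-bromoresorcinol 1 and 3-chloro-3-methylbut-1-yne 2. Bromine marks the future C1' and sits para to the ether oxygen, and the MOM ether shields the wrong ortho carbon. The forward reaction needs selective etherification of the hydroxyl remote from bromine.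

## Roads not taken

**Alternative 1:** build ring A around the side chain.
- Cut: C8a–C8 and C7–C6 of ring A, with C4a–C8a broken and re-formed on the way.
- Forward key step: the cyclobutenone A2, which already carries the silylated (S)-side chain, is heated with the siloxyalkyne A3. Electrocyclic opening to a vinylketene, [2+2] addition of the alkyne, a second 4π opening and 6π closure give the phenol A1 (Danheiser benzannulation).
- Merits: the side chain is placed between the two siloxy carbons by construction, so the C6/C8 question never arises. The carbinol can be made on a small acyclic fragment where no chromene or chromone competes for the oxidant. In both respects this road is better than the chosen one.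
- Weak points: A1 is still only ring A. C4a must then be acylated and rings C and B added while a secondary allylic silyl ether and a 1,1-disubstituted alkene are carried through electrophilic steps; an iodine-mediated chromone closure would invite iodoetherification of that alkene. A2 is a bespoke, heat-sensitive compound that needs several steps and its own source of chirality, and the benzannulation runs at 80–150 °C on that fragment.
- Comparison: the chosen plan buys ring A as 8. Against the built-in regiochemistry of A1 it sets the regiospecific ortho-Claisen shift of step 8, and against the freedom of an early epoxidation it sets the hydroxyl-directed chemoselectivity of step 14. It wins on step economy, because Alternative 1 spends its key step on a ring that is commercially available and still needs an asymmetric step of the same kind.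

**Alternative 2:** close ring C last, at C3–C4.
- Cut: C3–C4.
- Forward key step: the keto aldehyde A5 (ring A aldehyde whose O1 carries the CH2–CO–ring B unit) is treated with an N-heterocyclic carbene. The acyl anion equivalent formed at the aldehyde carbon adds to the tethered ketone and gives the 3-hydroxy-3-arylchroman-4-one A4 as C3 epimers. Water must then be eliminated across C2–C3.
- Merits: the two aryl halves are joined by a simple phenol alkylation, no Pd catalyst and no 3-iodochromone are needed, and the C3 epimers do not matter because C3 becomes sp2. In convergence it equals the chosen plan.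
- Weak points: the aldehyde of A5 lies between two ortho oxygens and is electron-rich, so the acyl anion equivalent forms slowly. The basic conditions favour intramolecular aldol condensation of the α-aryloxy ketone onto the aldehyde (the Rap–Stoermer pathway). Dehydration of the tertiary alcohol needs acid or sulfonate activation in the presence of the allylic silyl ether and the chromene. The ring A aldehyde must already carry the side chain on the right carbon, so the key step solves neither the C6/C8 problem nor the stereocentre.
- Comparison: the chosen plan forms the same core by a cross-coupling with broad precedent for 2'-oxygenated rings B and needs no late dehydration. Against the metal-free ring closure of Alternative 2 it sets only the cost of a Pd catalyst and one borylation step.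

**Alternative 3:** close ring D last.
- Cut: C5'–C4(D) and O–C2(D).
- Forward key step: the 4'-O-(1,1-dimethylpropargyl) ether A7 is heated. A [3,3] shift to C5', enolisation, a 1,5-hydrogen shift and oxa-6π closure give the chromene A6, which lacks only desilylation.
- Merits: the cascade is reliable and is the reaction used in step 3 of the chosen route. Placed last, it keeps the chromene alkene out of the metathesis and epoxidation steps, so the chemoselectivity on which step 14 depends would not be needed. This is a real advantage.
- Weak points: the tertiary propargyl ether must be put on O4' alone among four phenols, which costs orthogonal protection. C5' versus C3' is decided on the most valuable intermediate with a silyl ether as the only bias. The secondary allylic silyl ether, the isopropenyl group and a free chelated 5-hydroxyl must survive 180–200 °C.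
- Comparison: the chosen plan runs the same cascade on 4, where bromine marks C1', the flanking MOM ether shields the wrong ortho carbon, and a minor isomer can be removed on scale. Against Alternative 3 it must set the burden of carrying the ring D alkene through steps 12 to 16. It does so with reagents that do not attack an unfunctionalised styrene-type alkene: a metathesis catalyst, a hydroxyl-bound titanium peroxide, and Zn. Alternative 3 does not create the stereocentre either.

Key step: step 14

Abbreviations: MOM = methoxymethyl, TBS = tert-butyldimethylsilyl, pin = pinacolato. Remark: the tertiary propargylic unit is used as its commercial chloride 2.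

Step 1
Reactants: 1 4-bromoresorcinol (4-bromobenzene-1,3-diol); 2 3-chloro-3-methylbut-1-yne
Product: 3 2-bromo-5-[(2-methylbut-3-yn-2-yl)oxy]phenol
Conditions: K2CO3, KI, CuI (cat.), acetone, 55 °C
Reagents that add atoms: none
Why: Williamson-type O-alkylation with CuI-assisted ionisation of the tertiary propargylic chloride. The hydroxyl para to bromine is the less hindered and the more nucleophilic one (the ortho-bromo phenoxide is less basic and shielded), so mono-etherification should occur there with one equivalent of 2.

Step 2
Reactants: 3 2-bromo-5-[(2-methylbut-3-yn-2-yl)oxy]phenol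
Product: 4 1-bromo-2-(methoxymethoxy)-4-[(2-methylbut-3-yn-2-yl)oxy]benzene
Conditions: MOMCl, iPr2NEt, CH2Cl2, 0 °C to rt
Reagents that add atoms: chloromethyl methyl ether, COCCl
Why: Standard MOM ether formation (O-alkylation with an α-chloro ether). It masks the remaining phenol for lithiation and coupling and adds bulk beside the ring carbon that must stay unsubstituted.

Step 3
Reactants: 4 1-bromo-2-(methoxymethoxy)-4-[(2-methylbut-3-yn-2-yl)oxy]benzene
Product: 5 6-bromo-7-(methoxymethoxy)-2,2-dimethyl-2H-chromene
Conditions: N,N-diethylaniline, 190 °C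
Reagents that add atoms: none
Why: Aryl propargyl ether Claisen rearrangement: [3,3] shift to a free ortho carbon, tautomerisation, 1,5-hydrogen shift and oxa-6π electrocyclisation close ring D. The ortho carbon between the two oxygens is shielded by the MOM ether, which bromine pushes towards it, so closure should occur at the carbon para to that ether, as with 3-alkoxyphenyl ethers of this type.

Step 4
Reactants: 5 6-bromo-7-(methoxymethoxy)-2,2-dimethyl-2H-chromene
Product: 7 2-[7-(methoxymethoxy)-2,2-dimethyl-2H-chromen-6-yl]-4,4,5,5-tetramethyl-1,3,2-dioxaborolane, via aryllithium 6 (not isolated)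
Conditions: n-BuLi, THF, −78 °C; then iPrOBpin, −78 °C to rt
Reagents that add atoms: 2-isopropoxy-4,4,5,5-tetramethyl-1,3,2-dioxaborolane, CC(C)OB1OC(C)(C)C(C)(C)O1; n-butyllithium, [Li]CCCC (lithium of 6 only)
Why: Lithium–bromine exchange is faster than ortho-lithiation at −78 °C, and the aryllithium is trapped by the borate ester (borylation). The chromene alkene and the acetal are inert to n-BuLi at this temperature.

Step 5
Reactants: 8 2,4,6-trihydroxyacetophenone
Product: 9 1-[2,6-dihydroxy-4-(methoxymethoxy)phenyl]ethan-1-one
Conditions: MOMCl (1.0 equiv), iPr2NEt, THF, 0 °C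
Reagents that add atoms: chloromethyl methyl ether, COCCl
Why: Selective O-alkylation: the 4-hydroxyl is the only one not hydrogen-bonded to the acetyl group and is the most acidic, so one equivalent of the chloro ether should protect it first.

Step 6
Reactants: 9 1-[2,6-dihydroxy-4-(methoxymethoxy)phenyl]ethan-1-one; 10 allyl bromide (3-bromoprop-1-ene)
Product: 11 1-[2-hydroxy-4-(methoxymethoxy)-6-(prop-2-en-1-yloxy)phenyl]ethan-1-one
Conditions: K2CO3, acetone, 56 °C
Reagents that add atoms: none
Why: Williamson etherification. The two free hydroxyls of 9 are equivalent, and once one is allylated the other is locked in a hydrogen bond to the ketone and reacts far more slowly, so mono-allylation is expected.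

Step 7
Reactants: 11 1-[2-hydroxy-4-(methoxymethoxy)-6-(prop-2-en-1-yloxy)phenyl]ethan-1-one
Product: 13 3-iodo-7-(methoxymethoxy)-5-(prop-2-en-1-yloxy)-4H-chromen-4-one, via enaminone 12 (not isolated)
Conditions: Me2NCH(OMe)2, 95 °C; concentrate; then I2, pyridine, CHCl3, rt
Reagents that add atoms: N,N-dimethylformamide dimethyl acetal, COC(OC)N(C)C (supplies C2–H); iodine, II
Why: Condensation of the methyl ketone with the amide acetal gives the enaminone. Iodine then iodinates its α-carbon and the free phenol adds to the β-carbon with loss of dimethylamine (iodocyclisation to a 3-iodochromone). Only one ortho oxygen is free, so the allyloxy group must end up on C5.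

Step 8
Reactants: 13 3-iodo-7-(methoxymethoxy)-5-(prop-2-en-1-yloxy)-4H-chromen-4-one
Product: 14 5-hydroxy-3-iodo-7-(methoxymethoxy)-6-(prop-2-en-1-yl)-4H-chromen-4-one
Conditions: 1,2-dichlorobenzene, 180 °C
Reagents that add atoms: none
Why: Aromatic Claisen rearrangement: the allyl group migrates with exchange of its termini to C6, the only unsubstituted ortho position of O5, and the dienone tautomerises to the chelated 5-phenol. The new hydrogen bond to C4=O makes the tautomerisation fast compared with an onward Cope shift.

Step 9
Reactants: 14 5-hydroxy-3-iodo-7-(methoxymethoxy)-6-(prop-2-en-1-yl)-4H-chromen-4-one; 7 2-[7-(methoxymethoxy)-2,2-dimethyl-2H-chromen-6-yl]-4,4,5,5-tetramethyl-1,3,2-dioxaborolane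
Product: 15 5-hydroxy-7-(methoxymethoxy)-3-[7-(methoxymethoxy)-2,2-dimethyl-2H-chromen-6-yl]-6-(prop-2-en-1-yl)-4H-chromen-4-one
Conditions: Pd(dppf)Cl2 (cat.), K2CO3, 1,4-dioxane/H2O, 80 °C
Reagents that add atoms: none
Why: Suzuki–Miyaura coupling: zerovalent palladium inserts into the activated C3–I bond of the α-iodoenone and the aryl boronate transmetalates, the standard entry to 2'-oxygenated isoflavones. The chelated 5-hydroxyl and the terminal alkene are tolerated.

Step 10
Reactants: 15 5-hydroxy-7-(methoxymethoxy)-3-[7-(methoxymethoxy)-2,2-dimethyl-2H-chromen-6-yl]-6-(prop-2-en-1-yl)-4H-chromen-4-one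
Product: 16 5,7-dihydroxy-3-(7-hydroxy-2,2-dimethyl-2H-chromen-6-yl)-6-(prop-2-en-1-yl)-4H-chromen-4-one
Conditions: HCl (3 M aq.), MeOH/THF, 50 °C
Reagents that add atoms: none
Why: Acid-mediated acetal cleavage (transacetalisation of the MOM ethers to methanol). It is placed here because the only acid-sensitive unit present is the 2,2-dimethylchromene, which tolerates these conditions, whereas the later allylic alcohol would not.

Step 11
Reactants: 16 5,7-dihydroxy-3-(7-hydroxy-2,2-dimethyl-2H-chromen-6-yl)-6-(prop-2-en-1-yl)-4H-chromen-4-one
Product: 17 5,7-bis(tert-butyldimethylsilyloxy)-3-[7-(tert-butyldimethylsilyloxy)-2,2-dimethyl-2H-chromen-6-yl]-6-(prop-2-en-1-yl)-4H-chromen-4-one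
Conditions: TBSOTf, 2,6-lutidine, CH2Cl2, 0 °C to rt
Reagents that add atoms: tert-butyldimethylsilyl trifluoromethanesulfonate, CC(C)(C)[Si](C)(C)OS(=O)(=O)C(F)(F)F
Why: O-Silylation with a silyl triflate, which is reactive enough to cap the chelated and flanked 5-hydroxyl as well as the two free phenols. The three ethers keep the phenols off titanium in step 14 and are removed by fluoride at the end.

Step 12
Reactants: 17 5,7-bis(tert-butyldimethylsilyloxy)-3-[7-(tert-butyldimethylsilyloxy)-2,2-dimethyl-2H-chromen-6-yl]-6-(prop-2-en-1-yl)-4H-chromen-4-one; 18 methacrolein (2-methylprop-2-enal)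
Product: 19 (2E)-4-{5,7-bis(tert-butyldimethylsilyloxy)-3-[7-(tert-butyldimethylsilyloxy)-2,2-dimethyl-2H-chromen-6-yl]-4-oxo-4H-chromen-6-yl}-2-methylbut-2-enal
Conditions: second-generation Hoveyda–Grubbs catalyst (H2IMes)Cl2Ru=CH(C6H4-2-OiPr) (5 mol%), excess 18, CH2Cl2, 40 °C
Reagents that add atoms: none
Why: Olefin cross-metathesis of a terminal alkene with an α-substituted acrolein, which does not homodimerise and gives the trisubstituted enal as the thermodynamically favoured (E)-isomer. The cis-disubstituted chromene alkene next to a quaternary carbon is too hindered to enter the catalytic cycle.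

Step 13
Reactants: 19 (2E)-4-{5,7-bis(tert-butyldimethylsilyloxy)-3-[7-(tert-butyldimethylsilyloxy)-2,2-dimethyl-2H-chromen-6-yl]-4-oxo-4H-chromen-6-yl}-2-methylbut-2-enal
Product: 20 5,7-bis(tert-butyldimethylsilyloxy)-3-[7-(tert-butyldimethylsilyloxy)-2,2-dimethyl-2H-chromen-6-yl]-6-[(2E)-4-hydroxy-3-methylbut-2-en-1-yl]-4H-chromen-4-one
Conditions: NaBH4, CeCl3·7H2O, MeOH/THF, −40 °C
Reagents that add atoms: none
Why: Luche reduction: the cerium-activated aldehyde is reduced 1,2 at low temperature, much faster than the cross-conjugated chromone carbonyl, and the (E)-geometry is retained.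

Step 14
Reactants: 20 5,7-bis(tert-butyldimethylsilyloxy)-3-[7-(tert-butyldimethylsilyloxy)-2,2-dimethyl-2H-chromen-6-yl]-6-[(2E)-4-hydroxy-3-methylbut-2-en-1-yl]-4H-chromen-4-one
Product: 21 5,7-bis(tert-butyldimethylsilyloxy)-3-[7-(tert-butyldimethylsilyloxy)-2,2-dimethyl-2H-chromen-6-yl]-6-{[(2S,3S)-3-(hydroxymethyl)-3-methyloxiran-2-yl]methyl}-4H-chromen-4-one, the (2S,3S)-2,3-epoxy-2-methyl-4-arylbutan-1-ol
Conditions: Ti(OiPr)4 (cat.), L-(+)-diisopropyl tartrate, t-BuOOH (anhydrous, in decane), 4 Å molecular sieves, CH2Cl2, −20 °C
Reagents that add atoms: tert-butyl hydroperoxide, CC(C)(C)OO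
Why: Sharpless asymmetric epoxidation: the alkoxide of 20 and tert-butyl peroxide replace isopropoxide ligands on one titanium of the dimeric Ti(OiPr)4/tartrate complex, and the bound peroxide passes its distal oxygen to the alkene held by the alkoxide. The closest known reaction type is the epoxidation of (E)-3-substituted 2-methylprop-2-en-1-ols, among the most reactive and selective substrates of this catalyst. The oxirane closes by concerted syn oxygen-atom transfer that forms C2''–O and C3''–O together, so the (E)-geometry of 20 becomes the trans relation of CH2OH and CH2Ar. Both stereocentres (C3 of the epoxy alcohol = C2'' of the side chain, and C2 = C3'') are set at once by the L-(+)-tartrate ligand, which for this substitution pattern gives the (2S,3S)-epoxide; the substrate is achiral and exerts no control. The step needs enantiofacial selectivity, secured by the tartrate and by the single (E)-isomer from steps 12 and 13. It also needs chemoselectivity: at −20 °C only an alkene tethered to titanium through a hydroxyl is epoxidised, so the ring D chromene alkene and the electron-poor C2=C3 bond of the chromone stay untouched. The three silyl ethers, above all that on O5, prevent phenoxide or chelate binding to titanium and prevent a phenol from opening the new epoxide, and the sieves keep the catalyst turning over.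

Step 15
Reactants: 21 the (2S,3S)-epoxy alcohol
Product: 22 5,7-bis(tert-butyldimethylsilyloxy)-3-[7-(tert-butyldimethylsilyloxy)-2,2-dimethyl-2H-chromen-6-yl]-6-{[(2S,3R)-3-(iodomethyl)-3-methyloxiran-2-yl]methyl}-4H-chromen-4-one (same spatial arrangement as 21)
Conditions: I2, PPh3, imidazole, THF, 0 °C
Reagents that add atoms: iodine, II
Why: Appel-type iodination of the primary alcohol through its alkoxyphosphonium salt, neutral and buffered by imidazole, a standard conversion of 2,3-epoxy alcohols. No stereocentre is touched; the descriptor of the methyl-bearing carbon changes only because iodine raises the rank of the CH2I group.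

Step 16
Reactants: 22 the epoxy iodide
Product: 23 5,7-bis(tert-butyldimethylsilyloxy)-3-[7-(tert-butyldimethylsilyloxy)-2,2-dimethyl-2H-chromen-6-yl]-6-[(2S)-2-hydroxy-3-methylbut-3-en-1-yl]-4H-chromen-4-one
Conditions: activated Zn dust, EtOH, 60 °C
Reagents that add atoms: none
Why: Zinc-mediated reductive elimination: Zn inserts into the C–I bond and the carbon–zinc bond expels the epoxide oxygen from C3'', which creates the C3''=C4'' alkene and the zinc alkoxide of the C2'' carbinol. The C2''–O bond is not broken, so the (S) configuration set in step 14 is carried over unchanged.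

Step 17
Reactants: 23 the tris-TBS ether of the target
Product: 24 5,7-dihydroxy-3-(7-hydroxy-2,2-dimethyl-2H-chromen-6-yl)-6-[(2S)-2-hydroxy-3-methylbut-3-en-1-yl]-4H-chromen-4-one (target)
Conditions: Bu4NF, AcOH, THF, 0 °C
Reagents that add atoms: none
Why: Fluoride-mediated cleavage of the three aryl silyl ethers. Acetic acid buffers the phenoxides, so neither the chromone nor the allylic alcohol is exposed to strong base or acid.

## Compound list

1 | 4-bromoresorcinol (4-bromobenzene-1,3-diol) | Oc1ccc(Br)c(O)c1 | starting material
2 | 3-chloro-3-methylbut-1-yne | CC(C)(Cl)C#C | starting material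
3 | 2-bromo-5-[(2-methylbut-3-yn-2-yl)oxy]phenol | C#CC(C)(C)Oc1ccc(Br)c(O)c1 | intermediate
4 | 1-bromo-2-(methoxymethoxy)-4-[(2-methylbut-3-yn-2-yl)oxy]benzene | C#CC(C)(C)Oc1ccc(Br)c(OCOC)c1 | intermediate
5 | 6-bromo-7-(methoxymethoxy)-2,2-dimethyl-2H-chromene | CC1(C)C=Cc2cc(Br)c(OCOC)cc2O1 | intermediate
6 | [7-(methoxymethoxy)-2,2-dimethyl-2H-chromen-6-yl]lithium | CC1(C)C=Cc2cc([Li])c(OCOC)cc2O1 | intermediate (not isolated)
7 | 2-[7-(methoxymethoxy)-2,2-dimethyl-2H-chromen-6-yl]-4,4,5,5-tetramethyl-1,3,2-dioxaborolane | CC1(C)C=Cc2cc(B3OC(C)(C)C(C)(C)O3)c(OCOC)cc2O1 | intermediate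
8 | 2,4,6-trihydroxyacetophenone | CC(=O)c1c(O)cc(O)cc1O | starting material
9 | 1-[2,6-dihydroxy-4-(methoxymethoxy)phenyl]ethan-1-one | CC(=O)c1c(O)cc(OCOC)cc1O | intermediate
10 | allyl bromide (3-bromoprop-1-ene) | C=CCBr | starting material
11 | 1-[2-hydroxy-4-(methoxymethoxy)-6-(prop-2-en-1-yloxy)phenyl]ethan-1-one | CC(=O)c1c(O)cc(OCOC)cc1OCC=C | intermediate
12 | (2E)-3-(dimethylamino)-1-[2-hydroxy-4-(methoxymethoxy)-6-(prop-2-en-1-yloxy)phenyl]prop-2-en-1-one | CN(C)/C=C/C(=O)c1c(O)cc(OCOC)cc1OCC=C | intermediate (not isolated)
13 | 3-iodo-7-(methoxymethoxy)-5-(prop-2-en-1-yloxy)-4H-chromen-4-one | C=CCOc1cc(OCOC)cc2occ(I)c(=O)c12 | intermediate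
14 | 5-hydroxy-3-iodo-7-(methoxymethoxy)-6-(prop-2-en-1-yl)-4H-chromen-4-one | C=CCc1c(OCOC)cc2occ(I)c(=O)c2c1O | intermediate
15 | 5-hydroxy-7-(methoxymethoxy)-3-[7-(methoxymethoxy)-2,2-dimethyl-2H-chromen-6-yl]-6-(prop-2-en-1-yl)-4H-chromen-4-one | C=CCc1c(OCOC)cc2occ(-c3cc4c(cc3OCOC)OC(C)(C)C=C4)c(=O)c2c1O | intermediate
16 | 5,7-dihydroxy-3-(7-hydroxy-2,2-dimethyl-2H-chromen-6-yl)-6-(prop-2-en-1-yl)-4H-chromen-4-one | C=CCc1c(O)cc2occ(-c3cc4c(cc3O)OC(C)(C)C=C4)c(=O)c2c1O | intermediate
17 | 5,7-bis(tert-butyldimethylsilyloxy)-3-[7-(tert-butyldimethylsilyloxy)-2,2-dimethyl-2H-chromen-6-yl]-6-(prop-2-en-1-yl)-4H-chromen-4-one | C=CCc1c(O[Si](C)(C)C(C)(C)C)cc2occ(-c3cc4c(cc3O[Si](C)(C)C(C)(C)C)OC(C)(C)C=C4)c(=O)c2c1O[Si](C)(C)C(C)(C)C | intermediate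
18 | methacrolein (2-methylprop-2-enal) | CC(=C)C=O | starting material
19 | (2E)-4-{5,7-bis(tert-butyldimethylsilyloxy)-3-[7-(tert-butyldimethylsilyloxy)-2,2-dimethyl-2H-chromen-6-yl]-4-oxo-4H-chromen-6-yl}-2-methylbut-2-enal | O=C/C(C)=C/Cc1c(O[Si](C)(C)C(C)(C)C)cc2occ(-c3cc4c(cc3O[Si](C)(C)C(C)(C)C)OC(C)(C)C=C4)c(=O)c2c1O[Si](C)(C)C(C)(C)C | intermediate
20 | 5,7-bis(tert-butyldimethylsilyloxy)-3-[7-(tert-butyldimethylsilyloxy)-2,2-dimethyl-2H-chromen-6-yl]-6-[(2E)-4-hydroxy-3-methylbut-2-en-1-yl]-4H-chromen-4-one | OC/C(C)=C/Cc1c(O[Si](C)(C)C(C)(C)C)cc2occ(-c3cc4c(cc3O[Si](C)(C)C(C)(C)C)OC(C)(C)C=C4)c(=O)c2c1O[Si](C)(C)C(C)(C)C | intermediate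
21 | 5,7-bis(tert-butyldimethylsilyloxy)-3-[7-(tert-butyldimethylsilyloxy)-2,2-dimethyl-2H-chromen-6-yl]-6-{[(2S,3S)-3-(hydroxymethyl)-3-methyloxiran-2-yl]methyl}-4H-chromen-4-one | OC[C@]1(C)O[C@H]1Cc1c(O[Si](C)(C)C(C)(C)C)cc2occ(-c3cc4c(cc3O[Si](C)(C)C(C)(C)C)OC(C)(C)C=C4)c(=O)c2c1O[Si](C)(C)C(C)(C)C | intermediate
22 | 5,7-bis(tert-butyldimethylsilyloxy)-3-[7-(tert-butyldimethylsilyloxy)-2,2-dimethyl-2H-chromen-6-yl]-6-{[(2S,3R)-3-(iodomethyl)-3-methyloxiran-2-yl]methyl}-4H-chromen-4-one | IC[C@]1(C)O[C@H]1Cc1c(O[Si](C)(C)C(C)(C)C)cc2occ(-c3cc4c(cc3O[Si](C)(C)C(C)(C)C)OC(C)(C)C=C4)c(=O)c2c1O[Si](C)(C)C(C)(C)C | intermediate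
23 | 5,7-bis(tert-butyldimethylsilyloxy)-3-[7-(tert-butyldimethylsilyloxy)-2,2-dimethyl-2H-chromen-6-yl]-6-[(2S)-2-hydroxy-3-methylbut-3-en-1-yl]-4H-chromen-4-one | C=C(C)[C@@H](O)Cc1c(O[Si](C)(C)C(C)(C)C)cc2occ(-c3cc4c(cc3O[Si](C)(C)C(C)(C)C)OC(C)(C)C=C4)c(=O)c2c1O[Si](C)(C)C(C)(C)C | intermediate
24 | 5,7-dihydroxy-3-(7-hydroxy-2,2-dimethyl-2H-chromen-6-yl)-6-[(2S)-2-hydroxy-3-methylbut-3-en-1-yl]-4H-chromen-4-one | C=C(C)[C@@H](O)Cc1c(O)cc2occ(-c3cc4c(cc3O)OC(C)(C)C=C4)c(=O)c2c1O | target

## Step count and least certain steps

Total: 17 steps. Longest linear sequence: 13 steps (steps 5–17 from 8, or steps 1–4 and 9–17 from 1).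

**Step 14 (key step).** The most likely failure is erosion of enantiofacial selectivity, with slow turnover, through a tartrate-free titanium pathway. This would arise if the chromone carbonyl, or an O5 that has lost its labile silyl group, binds the metal. Fallback: the stereocentre is corrected by reduction instead of epoxidation. The fallback sets out from 23 of insufficient enantiomeric purity, obtained through steps 15 and 16. Dess–Martin periodinane (NaHCO3, CH2Cl2) oxidises the carbinol to 5,7-bis(tert-butyldimethylsilyloxy)-3-[7-(tert-butyldimethylsilyloxy)-2,2-dimethyl-2H-chromen-6-yl]-6-(3-methyl-2-oxobut-3-en-1-yl)-4H-chromen-4-one F1. CBS reduction with the (R)-2-methyl oxazaborolidine and catecholborane (toluene, −78 °C) then returns to 23. The isopropenyl group should act as the large substituent, so the (R)-catalyst is expected to give the (S)-alcohol.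

**Step 1.** The risk is etherification at the hydroxyl next to bromine, or at both hydroxyls, because the ortho-bromo phenoxide is the more abundant anion. Fallback: from 1, the ring is built by C–C bond formation first. Condensation with 3-methylbut-2-enal (ethylenediammonium diacetate, xylene, heat) should proceed by Knoevenagel-type attack of the carbon para to the hindered hydroxyl and oxa-6π closure, and give 6-bromo-2,2-dimethyl-2H-chromen-7-ol F2. MOM protection (MOMCl, iPr2NEt) returns to the route at 5.

**Step 8.** The risk is loss of iodine, or onward migration of the allyl group to C8, at the temperature the rearrangement needs. Fallback: the order of coupling and rearrangement is reversed. From 13, Suzuki–Miyaura coupling with 7 (Pd(dppf)Cl2, K2CO3) gives 7-(methoxymethoxy)-3-[7-(methoxymethoxy)-2,2-dimethyl-2H-chromen-6-yl]-5-(prop-2-en-1-yloxy)-4H-chromen-4-one F3. Its Claisen rearrangement (N,N-diethylaniline, 190 °C) returns to the route at 15.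

**Step 11.** The risk is incomplete silylation of the chelated O5, which is flanked by the allyl group, or loss of this most labile silyl ether in steps 13 to 16. Fallback: the phenols are silylated in two stages with a change of mechanism at O5. From 16, TBSCl and imidazole in DMF give 6-allyl-7-(tert-butyldimethylsilyloxy)-3-[7-(tert-butyldimethylsilyloxy)-2,2-dimethyl-2H-chromen-6-yl]-5-hydroxy-4H-chromen-4-one F4. Its 5-hydroxyl is then deprotonated with NaH in THF and the free phenoxide trapped with TBSCl, which returns to the route at 17.

**Step 12.** The risk is isomerisation of the allyl group into conjugation with ring A, or slow metathesis of the electron-poor partner at an alkene shielded by two siloxy groups. Fallback: the oxygen is introduced after the carbon skeleton. From 17, cross-metathesis in 2-methylbut-2-ene as solvent (same catalyst) gives 5,7-bis(tert-butyldimethylsilyloxy)-3-[7-(tert-butyldimethylsilyloxy)-2,2-dimethyl-2H-chromen-6-yl]-6-(3-methylbut-2-en-1-yl)-4H-chromen-4-one F5. Allylic oxidation of its (E)-methyl group with SeO2 (cat.) and t-BuOOH in CH2Cl2 returns to the route at 20, bypassing 19.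

## Further compounds

F1 | step 14 | 5,7-bis(tert-butyldimethylsilyloxy)-3-[7-(tert-butyldimethylsilyloxy)-2,2-dimethyl-2H-chromen-6-yl]-6-(3-methyl-2-oxobut-3-en-1-yl)-4H-chromen-4-one | C=C(C)C(=O)Cc1c(O[Si](C)(C)C(C)(C)C)cc2occ(-c3cc4c(cc3O[Si](C)(C)C(C)(C)C)OC(C)(C)C=C4)c(=O)c2c1O[Si](C)(C)C(C)(C)C
F2 | step 1 | 6-bromo-2,2-dimethyl-2H-chromen-7-ol | CC1(C)C=Cc2cc(Br)c(O)cc2O1
F3 | step 8 | 7-(methoxymethoxy)-3-[7-(methoxymethoxy)-2,2-dimethyl-2H-chromen-6-yl]-5-(prop-2-en-1-yloxy)-4H-chromen-4-one | C=CCOc1cc(OCOC)cc2occ(-c3cc4c(cc3OCOC)OC(C)(C)C=C4)c(=O)c12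
F4 | step 11 | 7-(tert-butyldimethylsilyloxy)-3-[7-(tert-butyldimethylsilyloxy)-2,2-dimethyl-2H-chromen-6-yl]-5-hydroxy-6-(prop-2-en-1-yl)-4H-chromen-4-one | C=CCc1c(O[Si](C)(C)C(C)(C)C)cc2occ(-c3cc4c(cc3O[Si](C)(C)C(C)(C)C)OC(C)(C)C=C4)c(=O)c2c1O
F5 | step 12 | 5,7-bis(tert-butyldimethylsilyloxy)-3-[7-(tert-butyldimethylsilyloxy)-2,2-dimethyl-2H-chromen-6-yl]-6-(3-methylbut-2-en-1-yl)-4H-chromen-4-one | CC(C)=CCc1c(O[Si](C)(C)C(C)(C)C)cc2occ(-c3cc4c(cc3O[Si](C)(C)C(C)(C)C)OC(C)(C)C=C4)c(=O)c2c1O[Si](C)(C)C(C)(C)C
A1 | alternative 1 | (S)-4-[2-(tert-butyldimethylsilyloxy)-3-methylbut-3-enyl]-3,5-bis(triisopropylsilyloxy)phenol | C=C(C)[C@@H](O[Si](C)(C)C(C)(C)C)Cc1c(O[Si](C(C)C)(C(C)C)C(C)C)cc(O)cc1O[Si](C(C)C)(C(C)C)C(C)C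
A2 | alternative 1 | 2-[(2S)-2-(tert-butyldimethylsilyloxy)-3-methylbut-3-enyl]-3-(triisopropylsilyloxy)cyclobut-2-en-1-one | C=C(C)[C@@H](O[Si](C)(C)C(C)(C)C)CC1=C(O[Si](C(C)C)(C(C)C)C(C)C)CC1=O
A3 | alternative 1 | (triisopropylsilyloxy)ethyne | C#CO[Si](C(C)C)(C(C)C)C(C)C
A4 | alternative 2 | 5,7-bis(tert-butyldimethylsilyloxy)-6-[(2S)-2-(tert-butyldimethylsilyloxy)-3-methylbut-3-enyl]-3-hydroxy-3-[7-(tert-butyldimethylsilyloxy)-2,2-dimethyl-2H-chromen-6-yl]chroman-4-one (C3 epimers) | C=C(C)[C@@H](O[Si](C)(C)C(C)(C)C)Cc1c(O[Si](C)(C)C(C)(C)C)cc2c(c1O[Si](C)(C)C(C)(C)C)C(=O)C(O)(c1cc3c(cc1O[Si](C)(C)C(C)(C)C)OC(C)(C)C=C3)CO2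
A5 | alternative 2 | 2,4-bis(tert-butyldimethylsilyloxy)-3-[(2S)-2-(tert-butyldimethylsilyloxy)-3-methylbut-3-enyl]-6-{2-oxo-2-[7-(tert-butyldimethylsilyloxy)-2,2-dimethyl-2H-chromen-6-yl]ethoxy}benzaldehyde | C=C(C)[C@@H](O[Si](C)(C)C(C)(C)C)Cc1c(O[Si](C)(C)C(C)(C)C)cc(OCC(=O)c2cc3c(cc2O[Si](C)(C)C(C)(C)C)OC(C)(C)C=C3)c(C=O)c1O[Si](C)(C)C(C)(C)C
A6 | alternative 3 | 7-(tert-butyldimethylsilyloxy)-3-[7-(tert-butyldimethylsilyloxy)-2,2-dimethyl-2H-chromen-6-yl]-6-[(2S)-2-(tert-butyldimethylsilyloxy)-3-methylbut-3-enyl]-5-hydroxy-4H-chromen-4-one | C=C(C)[C@@H](O[Si](C)(C)C(C)(C)C)Cc1c(O[Si](C)(C)C(C)(C)C)cc2occ(-c3cc4c(cc3O[Si](C)(C)C(C)(C)C)OC(C)(C)C=C4)c(=O)c2c1O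
A7 | alternative 3 | 7-(tert-butyldimethylsilyloxy)-3-[2-(tert-butyldimethylsilyloxy)-4-(2-methylbut-3-yn-2-yloxy)phenyl]-6-[(2S)-2-(tert-butyldimethylsilyloxy)-3-methylbut-3-enyl]-5-hydroxy-4H-chromen-4-one | C=C(C)[C@@H](O[Si](C)(C)C(C)(C)C)Cc1c(O[Si](C)(C)C(C)(C)C)cc2occ(-c3ccc(OC(C)(C)C#C)cc3O[Si](C)(C)C(C)(C)C)c(=O)c2c1O
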